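## The problem

Target 20 is a trimeric acylphloroglucinol. Central ring A (acyl at C1, hydroxyls at C2, C4 and C6) carries methylene bridges at C3 and C5 to outer rings B and C, which differ only in the C5' acyl group (acetyl on ring B, 2-methylpropanoyl on ring C). Because the outer rings differ, the two bridges must be made one after the other; the local symmetry of ring A makes C3 and C5 equivalent, so only the order has to be controlled, not the position. The single stereocentre, C2 of the (R)-2-methylbutanoyl chain, lies next to the ring A ketone. It can direct nothing, has to be bought with the acid, and is at risk in every step that can enolise the ketone or pass through a ketene. Seven free phenols make the final compound air-sensitive under base, and methylene-bridged phloroglucinols can exchange their arms under hot base or acid, so the endgame must be mild. The central difficulty is the methoxy group at C4' of each outer ring: it sits between the C3' methyl and the C5' acyl group, on the most hindered and hydrogen-bonded oxygen of what would be a triol, so selective O-methylation cannot place it. The enabling feature is that the 4'-deoxy outer ring has exactly one aromatic C–H bond, at C4', ortho to the C5' ketone, while ring A has none. A ketone-directed C–H oxygenation therefore has one possible site per outer ring, and with every other oxygen acetylated the new hydroxyl is the only one left to methylate.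

## Retrosynthesis

**20 back to 19 and 18 (seven acetyl C–O bonds, two O–CH3 bonds).** The free heptaphenol is made only in the last step, by methanolysis of heptaacetate 19. The two methyl groups are put on diol 18, in which the C4' hydroxyls of rings B and C are the only free oxygens. Their ring neighbours are a methyl and an acyl group, not an acetate, so no acetyl group can migrate onto them. The forward reactions must be a methylation that leaves aryl acetates alone and a deacetylation that does not enolise the ring A ketone.

**18 back to 16 (the C4'–O bonds of rings B and C).** This is the strategic cut. Bringing the oxygen in with a trihydroxytoluene building block would leave three phenols to tell apart, with the wanted one the least reactive. Cutting the C–O bond back to a C–H bond instead turns both outer rings into derivatives of 4-methylresorcinol and leaves no regiochemical choice. The forward step needs a twofold palladation at a C–H bond flanked by methyl and acyl, tolerance of seven acetates, and no loss of configuration next to the ring A ketone.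

**16 back to 15 (seven acetyl groups).** Peracetylation of heptaphenol 15 masks every oxygen that is to end up as a free hydroxyl and removes the phenols that an oxidant would attack. Acetyl is chosen because it is small enough for doubly flanked phenols and comes off under the mildest conditions.

**15 back to 13 and 7, and 13 back to 11 and 6 (the ring A C5–CH2 and C3–CH2 bonds).** The bridges are cut on the ring A side. Each outer ring has a single nucleophilic carbon (C1', between its two hydroxyls), which can be turned cleanly into a benzylic electrophile as Mannich base 6 or 7. Ring A ketone 11 offers two equivalent nucleophilic carbons. A one-pot formaldehyde condensation of all three rings would give a statistical set of trimers, so the arms are attached in sequence: 11 with 6 gives dimer 13, then 13 with 7 gives 15. The forward reactions must stop at one arm in the first coupling and must not exchange that arm in the second.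

**6 and 7 back to 3 and 5 (the C1'–CH2 bonds).** Aminomethylation of acylresorcinols 3 and 5 can only occur between the two hydroxyls, because the other free ring carbon is meta to both oxygens. The same substitution pattern that later leaves a single C–H bond for the key step also fixes the bridge position here.

**3 and 5 back to 1 with 2 or 4; 11 back to 9 and 8 (the aryl–acyl bonds).** Friedel–Crafts acylation of 4-methylresorcinol 1 with acetyl chloride 2 or 2-methylpropanoyl chloride 4 goes para to one hydroxyl and ortho to the other. Phloroglucinol 9 is acylated with chloride 10 made from (R)-2-methylbutanoic acid 8. All five starting materials are simple commercial compounds, and the stereocentre is taken from the chiral pool.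

## Roads not taken

**Alternative 1:** Ring A is built by a Danheiser benzannulation, cutting ring A bonds C1–C2, C2–C3 and C5–C6. Cyclobutenone A2, which already carries both benzyl-protected outer-ring arms, would open thermally to a vinylketene, add siloxyalkyne A3 in a [2+2] step, reopen and close by 6π electrocyclisation to phenol A1.
- Merits: both arms are fixed on separate carbons of the four-membered ring before the arene exists, so there is no statistical bridging and no arm exchange. The ring A oxygens also emerge differentiated. In this respect it is better than the chosen plan.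
- Weak points: it constructs the one ring that can be bought. A2 is a fully substituted cyclobutenone whose arms are complete outer rings, so the hard problem, the C4' methoxy group, must be solved beforehand by other means. After A1 the chiral acyl group still has to be introduced at C1 by Friedel–Crafts chemistry on much more valuable material, followed by removal of two silyl and four benzyl groups.
- Comparison: the chosen plan sets the symmetry of ring A and an excess of 11 against the bridging advantage, and is far shorter.

**Alternative 2:** Rings B and C are each closed at C5'–C6' by a twofold Claisen-type condensation. Bis(polyketo ester) A5, hung on ring A tris(benzyl ether), would be deprotonated at C3' of each chain; the dienolates would attack the ester carbonyls through C5' and aromatise to A4.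
- Merits: the C4' oxygen is a methyl enol ether from the start, so the methoxy position is settled without differentiating phenols and without a hindered C–H activation. On this point it is more secure than the chosen plan.
- Weak points: A5 has two chains with several acidic sites each. Competing aldol modes, O-cyclisation to pyranones and loss of methanol from the β-methoxy enone are all open, and both chains must fold correctly in one molecule. Assembly of A5 is long, and A4 still lacks the ring A acyl group, which would have to be added at a late stage before debenzylation.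
- Comparison: the chosen plan buys all three aromatic rings and has one C–H bond per ring to react, which it sets against the cleaner origin of the methoxy group here.

**Alternative 3:** The ring A acyl group and the C2 oxygen are introduced together by formal insertion of a ring A aryne into acid 8. Fluoride would release the C1–C2 aryne from silyl triflate A7; the carboxylate adds through oxygen at C2, and the aryl anion at C1 takes the acyl carbon to give A6.
- Merits: the chiral acyl group enters late, under fluoride conditions without Lewis acid, so the racemisation risk of a Friedel–Crafts acylation is avoided. This is a real advantage over step 5 of the chosen plan.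
- Weak points: A7 is a hexasubstituted benzene that needs both arms, the silyl and triflate groups and six benzyl ethers in place first. The sense of addition rests on one flanking benzyloxy group, and simple O-arylation without acyl transfer competes. The C4' methoxy problem is untouched and must be solved separately.
- Comparison: the chosen plan answers the racemisation risk with a low-temperature acylation and an organolithium fallback, and keeps the route short.

Key step: step 9

Remark on the chemistry: outer-ring locants count from the bridge carbon C1' (C2' and C6' oxygen, C3' methyl, C4' the oxygenation site, C5' acyl). Acid 8 is assumed to be purchasable as the single (R) enantiomer.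

## Route

Step 1
Reactants: 1 4-methylbenzene-1,3-diol; 2 acetyl chloride
Product: 3 1-(2,4-dihydroxy-5-methylphenyl)ethan-1-one
Conditions: AlCl3 (2.5 equiv), PhNO2, 0 → 60 °C; aq. HCl
Reagents that add atoms: none
Why: Friedel–Crafts acylation of a resorcinol goes para to one hydroxyl and ortho to the other; the carbon between the hydroxyls is more crowded and the carbon next to the methyl group is meta to both oxygens, and the first acyl group deactivates the ring against a second.

Step 2
Reactants: 1 4-methylbenzene-1,3-diol; 4 2-methylpropanoyl chloride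
Product: 5 1-(2,4-dihydroxy-5-methylphenyl)-2-methylpropan-1-one
Conditions: AlCl3 (2.5 equiv), PhNO2, 0 → 60 °C; aq. HCl
Reagents that add atoms: none
Why: The same Friedel–Crafts acylation as in step 1, with the same regiochemical control by the two hydroxyls.

Step 3
Reactants: 3 1-(2,4-dihydroxy-5-methylphenyl)ethan-1-one
Product: 6 1-[3-[(dimethylamino)methyl]-2,4-dihydroxy-5-methylphenyl]ethan-1-one
Conditions: 37% aq. CH2O, 40% aq. Me2NH, EtOH, rt
Reagents that add atoms: formaldehyde, C=O; dimethylamine, CNC
Why: Phenolic Mannich reaction; the iminium ion attacks the only activated ring carbon, the one between the two hydroxyls, since the remaining C–H is meta to both oxygens.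

Step 4
Reactants: 5 1-(2,4-dihydroxy-5-methylphenyl)-2-methylpropan-1-one
Product: 7 1-[3-[(dimethylamino)methyl]-2,4-dihydroxy-5-methylphenyl]-2-methylpropan-1-one
Conditions: 37% aq. CH2O, 40% aq. Me2NH, EtOH, rt
Reagents that add atoms: formaldehyde, C=O; dimethylamine, CNC
Why: The same phenolic Mannich reaction as in step 3, at the single carbon between the hydroxyls.

Step 5
Reactants: 8 (2R)-2-methylbutanoic acid; 9 benzene-1,3,5-triol (phloroglucinol)
Product: 11 (2R)-2-methyl-1-(2,4,6-trihydroxyphenyl)butan-1-one, via (2R)-2-methylbutanoyl chloride 10 (not isolated)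
Conditions: (COCl)2, DMF (cat.), CH2Cl2, 0 °C → rt; then 9, AlCl3 (4 equiv), PhNO2/CH2Cl2, 0 °C → rt; aq. HCl
Reagents that add atoms: none
Why: Acid chloride formation followed by Friedel–Crafts C-acylation of phloroglucinol, which stops at the monoketone because the acyl group deactivates the ring; the stereocentre is carried over from acid 8, and the low temperature is chosen to limit ketene or enol formation.

Step 6
Reactants: 11 (2R)-2-methyl-1-(2,4,6-trihydroxyphenyl)butan-1-one; 6 1-[3-[(dimethylamino)methyl]-2,4-dihydroxy-5-methylphenyl]ethan-1-one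
Product: 13 (2R)-1-[3-[(3-acetyl-2,6-dihydroxy-5-methylphenyl)methyl]-2,4,6-trihydroxyphenyl]-2-methylbutan-1-one, via ortho-quinone methide 12 (not isolated)
Conditions: 11 (2.5 equiv), 1,4-dioxane, 100 °C, Ar
Reagents that add atoms: none
Why: Thermal loss of dimethylamine from the ortho-hydroxybenzylamine gives ortho-quinone methide 12, which is captured by conjugate addition of the nucleophilic ring carbon of 11 (quinone methide arylation); the excess of 11 should hold the reaction at one arm, and the two free carbons of 11 are equivalent.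

Step 7
Reactants: 13 (2R)-1-[3-[(3-acetyl-2,6-dihydroxy-5-methylphenyl)methyl]-2,4,6-trihydroxyphenyl]-2-methylbutan-1-one; 7 1-[3-[(dimethylamino)methyl]-2,4-dihydroxy-5-methylphenyl]-2-methylpropan-1-one
Product: 15 (2R)-1-[3-[(3-acetyl-2,6-dihydroxy-5-methylphenyl)methyl]-5-[[2,6-dihydroxy-3-methyl-5-(2-methylpropanoyl)phenyl]methyl]-2,4,6-trihydroxyphenyl]-2-methylbutan-1-one, via ortho-quinone methide 14 (not isolated)
Conditions: 7 (1.3 equiv), 1,4-dioxane, 100 °C, Ar
Reagents that add atoms: none
Why: The same quinone methide arylation as in step 6; dimer 13 has a single nucleophilic ring carbon left (C5 of ring A), because the only C–H of its outer ring is meta to both hydroxyls.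

Step 8
Reactants: 15 (2R)-1-[3-[(3-acetyl-2,6-dihydroxy-5-methylphenyl)methyl]-5-[[2,6-dihydroxy-3-methyl-5-(2-methylpropanoyl)phenyl]methyl]-2,4,6-trihydroxyphenyl]-2-methylbutan-1-one
Product: 16 heptaacetate of 15, (2R)-1-[3-[(3-acetyl-2,6-diacetoxy-5-methylphenyl)methyl]-5-[[2,6-diacetoxy-3-methyl-5-(2-methylpropanoyl)phenyl]methyl]-2,4,6-triacetoxyphenyl]-2-methylbutan-1-one
Conditions: Ac2O, pyridine, DMAP (cat.), rt → 40 °C
Reagents that add atoms: acetic anhydride, CC(=O)OC(C)=O
Why: Exhaustive DMAP-catalysed O-acetylation; acetyl is small enough for the seven doubly flanked phenols, and pyridine is too weak a base to enolise the ring A ketone.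

Step 9
Reactants: 16 heptaacetate of 15
Product: 18 (2R)-1-[3-[(3-acetyl-2,6-diacetoxy-4-hydroxy-5-methylphenyl)methyl]-5-[[2,6-diacetoxy-4-hydroxy-3-methyl-5-(2-methylpropanoyl)phenyl]methyl]-2,4,6-triacetoxyphenyl]-2-methylbutan-1-one, via bis(trifluoroacetate) 17 (not isolated)
Conditions: Pd(OCOCF3)2 (20 mol%), PhI(OCOCF3)2 (5 equiv), ClCH2CH2Cl, 80 °C; then pH 7 phosphate buffer, THF, rt
Reagents that add atoms: [bis(trifluoroacetoxy)iodo]benzene, O=C(OI(OC(=O)C(F)(F)F)c1ccccc1)C(F)(F)F
Why: Each outer-ring ketone oxygen binds Pd(OCOCF3)2, and trifluoroacetate-assisted concerted metalation–deprotonation of the only ortho C–H bond, C4'–H, gives a five-membered palladacycle of divalent palladium. PhI(OCOCF3)2 oxidises it to a tetravalent palladium trifluoroacetate, and C–O reductive elimination forms the C4'–O bond as aryl trifluoroacetate 17 and returns divalent palladium; the buffered work-up cleaves only the much more labile trifluoroacetates to give 18. The closest known reaction type is the palladium-catalysed, ketone-directed ortho C–H hydroxylation of aryl alkyl ketones with trivalent iodine or persulfate oxidants. No ring is closed and no stereocentre is formed. The site selectivity needed is secured by the substrate: rings B and C each have one aromatic C–H bond, it is ortho to the ketone, and ring A has none. Chemoselectivity rests on the acetates, which keep the oxidant from dearomatising any phenol and leave the two new oxygens as the only free hydroxyls. Because the C–H bond lies between a methyl and an acyl group, a high catalyst loading and excess oxidant are planned, and the non-acidic solvent is chosen to limit enolisation of the ring A ketone so that the stereocentre should be retained.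

Step 10
Reactants: 18 bis(4'-hydroxy) heptaacetate
Product: 19 (2R)-1-[3-[(3-acetyl-2,6-diacetoxy-4-methoxy-5-methylphenyl)methyl]-5-[[2,6-diacetoxy-4-methoxy-3-methyl-5-(2-methylpropanoyl)phenyl]methyl]-2,4,6-triacetoxyphenyl]-2-methylbutan-1-one
Conditions: MeI (excess), Ag2O, MeCN, 40 °C, dark
Reagents that add atoms: iodomethane, CI
Why: Purdie-type O-methylation with Ag2O and MeI runs without soluble base, so the seven aryl acetates should stay in place; the two C4' hydroxyls are the only free ones and have no acetoxy neighbour from which an acetyl group could migrate.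

Step 11
Reactants: 19 bis(4'-methoxy) heptaacetate
Product: 20 (2R)-1-[3-[(3-acetyl-2,6-dihydroxy-4-methoxy-5-methylphenyl)methyl]-5-[[2,6-dihydroxy-4-methoxy-3-methyl-5-(2-methylpropanoyl)phenyl]methyl]-2,4,6-trihydroxyphenyl]-2-methylbutan-1-one
Conditions: K2CO3, MeOH, 0 °C, Ar; then dilute aq. HCl
Reagents that add atoms: none
Why: Base-mediated transesterification (methanolysis) of aryl acetates is fast at 0 °C and leaves aryl methyl ethers, ketones and the methylene bridges alone; once ring A is a phenoxide its ketone is a vinylogous carboxylate and resists enolisation, so the stereocentre should hold.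

## Compound list

1 | 4-methylbenzene-1,3-diol | Cc1ccc(O)cc1O | starting material
2 | acetyl chloride | CC(=O)Cl | starting material
3 | 1-(2,4-dihydroxy-5-methylphenyl)ethan-1-one | CC(=O)c1cc(C)c(O)cc1O | intermediate
4 | 2-methylpropanoyl chloride (isobutyryl chloride) | CC(C)C(=O)Cl | starting material
5 | 1-(2,4-dihydroxy-5-methylphenyl)-2-methylpropan-1-one | CC(C)C(=O)c1cc(C)c(O)cc1O | intermediate
6 | 1-[3-[(dimethylamino)methyl]-2,4-dihydroxy-5-methylphenyl]ethan-1-one | CC(=O)c1cc(C)c(O)c(CN(C)C)c1O | intermediate
7 | 1-[3-[(dimethylamino)methyl]-2,4-dihydroxy-5-methylphenyl]-2-methylpropan-1-one | CC(C)C(=O)c1cc(C)c(O)c(CN(C)C)c1O | intermediate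
8 | (2R)-2-methylbutanoic acid | CC[C@@H](C)C(=O)O | starting material
9 | benzene-1,3,5-triol (phloroglucinol) | Oc1cc(O)cc(O)c1 | starting material
10 | (2R)-2-methylbutanoyl chloride | CC[C@@H](C)C(=O)Cl | intermediate (not isolated)
11 | (2R)-2-methyl-1-(2,4,6-trihydroxyphenyl)butan-1-one | CC[C@@H](C)C(=O)c1c(O)cc(O)cc1O | intermediate
12 | 4-acetyl-3-hydroxy-6-methyl-2-methylidenecyclohexa-3,5-dien-1-one (ortho-quinone methide from 6) | CC(=O)C1=C(O)C(=C)C(=O)C(C)=C1 | intermediate (not isolated)
13 | (2R)-1-[3-[(3-acetyl-2,6-dihydroxy-5-methylphenyl)methyl]-2,4,6-trihydroxyphenyl]-2-methylbutan-1-one | CC[C@@H](C)C(=O)c1c(O)cc(O)c(Cc2c(O)c(C)cc(C(C)=O)c2O)c1O | intermediate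
14 | 3-hydroxy-6-methyl-2-methylidene-4-(2-methylpropanoyl)cyclohexa-3,5-dien-1-one (ortho-quinone methide from 7) | CC(C)C(=O)C1=C(O)C(=C)C(=O)C(C)=C1 | intermediate (not isolated)
15 | (2R)-1-[3-[(3-acetyl-2,6-dihydroxy-5-methylphenyl)methyl]-5-[[2,6-dihydroxy-3-methyl-5-(2-methylpropanoyl)phenyl]methyl]-2,4,6-trihydroxyphenyl]-2-methylbutan-1-one | CC[C@@H](C)C(=O)c1c(O)c(Cc2c(O)c(C)cc(C(C)=O)c2O)c(O)c(Cc2c(O)c(C)cc(C(=O)C(C)C)c2O)c1O | intermediate
16 | heptaacetate of 15, (2R)-1-[3-[(3-acetyl-2,6-diacetoxy-5-methylphenyl)methyl]-5-[[2,6-diacetoxy-3-methyl-5-(2-methylpropanoyl)phenyl]methyl]-2,4,6-triacetoxyphenyl]-2-methylbutan-1-one | CC[C@@H](C)C(=O)c1c(OC(C)=O)c(Cc2c(OC(C)=O)c(C)cc(C(C)=O)c2OC(C)=O)c(OC(C)=O)c(Cc2c(OC(C)=O)c(C)cc(C(=O)C(C)C)c2OC(C)=O)c1OC(C)=O | intermediate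
17 | heptaacetate 16 carrying a trifluoroacetoxy group at C4' of ring B and of ring C | CC[C@@H](C)C(=O)c1c(OC(C)=O)c(Cc2c(OC(C)=O)c(C)c(OC(=O)C(F)(F)F)c(C(C)=O)c2OC(C)=O)c(OC(C)=O)c(Cc2c(OC(C)=O)c(C)c(OC(=O)C(F)(F)F)c(C(=O)C(C)C)c2OC(C)=O)c1OC(C)=O | intermediate (not isolated)
18 | (2R)-1-[3-[(3-acetyl-2,6-diacetoxy-4-hydroxy-5-methylphenyl)methyl]-5-[[2,6-diacetoxy-4-hydroxy-3-methyl-5-(2-methylpropanoyl)phenyl]methyl]-2,4,6-triacetoxyphenyl]-2-methylbutan-1-one | CC[C@@H](C)C(=O)c1c(OC(C)=O)c(Cc2c(OC(C)=O)c(C)c(O)c(C(C)=O)c2OC(C)=O)c(OC(C)=O)c(Cc2c(OC(C)=O)c(C)c(O)c(C(=O)C(C)C)c2OC(C)=O)c1OC(C)=O | intermediate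
19 | (2R)-1-[3-[(3-acetyl-2,6-diacetoxy-4-methoxy-5-methylphenyl)methyl]-5-[[2,6-diacetoxy-4-methoxy-3-methyl-5-(2-methylpropanoyl)phenyl]methyl]-2,4,6-triacetoxyphenyl]-2-methylbutan-1-one | CC[C@@H](C)C(=O)c1c(OC(C)=O)c(Cc2c(OC(C)=O)c(C)c(OC)c(C(C)=O)c2OC(C)=O)c(OC(C)=O)c(Cc2c(OC(C)=O)c(C)c(OC)c(C(=O)C(C)C)c2OC(C)=O)c1OC(C)=O | intermediate
20 | (2R)-1-[3-[(3-acetyl-2,6-dihydroxy-4-methoxy-5-methylphenyl)methyl]-5-[[2,6-dihydroxy-4-methoxy-3-methyl-5-(2-methylpropanoyl)phenyl]methyl]-2,4,6-trihydroxyphenyl]-2-methylbutan-1-one | CC[C@@H](C)C(=O)c1c(O)c(Cc2c(O)c(C)c(OC)c(C(C)=O)c2O)c(O)c(Cc2c(O)c(C)c(OC)c(C(=O)C(C)C)c2O)c1O | target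

## Step count and risks

Total: 11 steps. Longest linear sequence: 8 steps (steps 1, 3, 6, 7, 8, 9, 10 and 11, from 1 to 20).

**Step 9 (key step).** The most likely failure is slow or incomplete twofold cyclopalladation, stalling at the monohydroxylated stage. The C4'–H bond is flanked by the C3' methyl group, the directing carbonyl is tilted by its C6' acetoxy neighbour, and the ring A ketone can hold palladium without offering a C–H bond. Long heating with the liberated CF3CO2H could also begin to exchange acetates or enolise the ring A ketone. The fallback moves the oxygenation to the monomers; it sets out from 3 and 5 and returns to the route at 20.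
- Acetylation (Ac2O, pyridine) would give 1-(2,4-diacetoxy-5-methylphenyl)ethan-1-one F1 and 1-(2,4-diacetoxy-5-methylphenyl)-2-methylpropan-1-one F2.
- Each has one ketone, one ortho C–H bond, no stereocentre and no bridge, so the hydroxylation of step 9 can be pushed with more catalyst and oxidant. It would give 1-[2,4-diacetoxy-5-methyl-6-(trifluoroacetoxy)phenyl]ethan-1-one F3 and 1-[2,4-diacetoxy-5-methyl-6-(trifluoroacetoxy)phenyl]-2-methylpropan-1-one F4, hydrolysed on work-up to 1-(2,4-diacetoxy-6-hydroxy-5-methylphenyl)ethan-1-one F5 and 1-(2,4-diacetoxy-6-hydroxy-5-methylphenyl)-2-methylpropan-1-one F6.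
- Methylation as in step 10 would give 1-(2,4-diacetoxy-6-methoxy-5-methylphenyl)ethan-1-one F7 and 1-(2,4-diacetoxy-6-methoxy-5-methylphenyl)-2-methylpropan-1-one F8. Methanolysis as in step 11 would give 1-(2,4-dihydroxy-6-methoxy-5-methylphenyl)ethan-1-one F9 and 1-(2,4-dihydroxy-6-methoxy-5-methylphenyl)-2-methylpropan-1-one F10.
- Mannich reaction as in step 3 would give 1-[3-[(dimethylamino)methyl]-2,4-dihydroxy-6-methoxy-5-methylphenyl]ethan-1-one F11 and 1-[3-[(dimethylamino)methyl]-2,4-dihydroxy-6-methoxy-5-methylphenyl]-2-methylpropan-1-one F12.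
- Heating F11 with excess 11 would pass through 4-acetyl-3-hydroxy-5-methoxy-6-methyl-2-methylidenecyclohexa-3,5-dien-1-one F13 to (2R)-1-[3-[(3-acetyl-2,6-dihydroxy-4-methoxy-5-methylphenyl)methyl]-2,4,6-trihydroxyphenyl]-2-methylbutan-1-one F14. Heating F14 with F12 would pass through 3-hydroxy-5-methoxy-6-methyl-2-methylidene-4-(2-methylpropanoyl)cyclohexa-3,5-dien-1-one F15 to 20.

**Step 5.** The stereocentre may be eroded during the Friedel–Crafts acylation, through ketene formation from chloride 10 or AlCl3-promoted enolisation of the product ketone. The fallback replaces electrophilic acylation by an organolithium ketone synthesis; it sets out from 8 and 9 and returns at 11. Acid 8 would be converted with MeNHOMe·HCl and a carbodiimide into (2R)-N-methoxy-N,2-dimethylbutanamide F16. Phloroglucinol 9 would be converted with MeOCH2Cl and i-Pr2NEt into 1,3,5-tris(methoxymethoxy)benzene F17. Lithiation of F17 with n-BuLi between two of its ether groups would give 2-lithio-1,3,5-tris(methoxymethoxy)benzene F18, which adds to F16 at −78 °C to give (2R)-2-methyl-1-[2,4,6-tris(methoxymethoxy)phenyl]butan-1-one F19. HCl in MeOH at room temperature would release 11.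

**Step 7.** Quinone methide 14 may be consumed by self-addition before the hindered, poorly soluble dimer 13 captures it. The arm already present may also be exchanged by reversible loss of 12 from 13, which would lead to symmetric trimers. The fallback reverses the polarity of the second bridge; it sets out from 13 and returns at 15. Aminomethylation of the last free ring A carbon of 13 (CH2O, Me2NH) would give (2R)-1-[3-[(3-acetyl-2,6-dihydroxy-5-methylphenyl)methyl]-5-[(dimethylamino)methyl]-2,4,6-trihydroxyphenyl]-2-methylbutan-1-one F20. Heating F20 with an excess of monomer 5 would pass through (2R)-configured 2-[(3-acetyl-2,6-dihydroxy-5-methylphenyl)methyl]-3,5-dihydroxy-4-(2-methylbutanoyl)-6-methylidenecyclohexa-2,4-dien-1-one F21, which 5 captures at the carbon between its hydroxyls to give 15.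

**Step 10.** Etherification of the two hindered, hydrogen-bonded hydroxyls may be incomplete, and on long exposure acetyl groups may transfer between molecules onto the free phenols. The fallback, from 18 to 19, replaces alkylation of the phenol by a Mitsunobu redox condensation (MeOH, PPh3, diisopropyl azodicarboxylate, THF, rt). Here methanol is activated as an alkoxyphosphonium ion under neutral conditions and no new compound is made on the way.

## Further compounds

F1 | step 9 | 1-(2,4-diacetoxy-5-methylphenyl)ethan-1-one | CC(=O)c1cc(C)c(OC(C)=O)cc1OC(C)=O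
F2 | step 9 | 1-(2,4-diacetoxy-5-methylphenyl)-2-methylpropan-1-one | CC(C)C(=O)c1cc(C)c(OC(C)=O)cc1OC(C)=O
F3 | step 9 | 1-[2,4-diacetoxy-5-methyl-6-(trifluoroacetoxy)phenyl]ethan-1-one | CC(=O)c1c(OC(=O)C(F)(F)F)c(C)c(OC(C)=O)cc1OC(C)=O
F4 | step 9 | 1-[2,4-diacetoxy-5-methyl-6-(trifluoroacetoxy)phenyl]-2-methylpropan-1-one | CC(C)C(=O)c1c(OC(=O)C(F)(F)F)c(C)c(OC(C)=O)cc1OC(C)=O
F5 | step 9 | 1-(2,4-diacetoxy-6-hydroxy-5-methylphenyl)ethan-1-one | CC(=O)c1c(O)c(C)c(OC(C)=O)cc1OC(C)=O
F6 | step 9 | 1-(2,4-diacetoxy-6-hydroxy-5-methylphenyl)-2-methylpropan-1-one | CC(C)C(=O)c1c(O)c(C)c(OC(C)=O)cc1OC(C)=O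
F7 | step 9 | 1-(2,4-diacetoxy-6-methoxy-5-methylphenyl)ethan-1-one | CC(=O)c1c(OC)c(C)c(OC(C)=O)cc1OC(C)=O
F8 | step 9 | 1-(2,4-diacetoxy-6-methoxy-5-methylphenyl)-2-methylpropan-1-one | CC(C)C(=O)c1c(OC)c(C)c(OC(C)=O)cc1OC(C)=O
F9 | step 9 | 1-(2,4-dihydroxy-6-methoxy-5-methylphenyl)ethan-1-one | CC(=O)c1c(OC)c(C)c(O)cc1O
F10 | step 9 | 1-(2,4-dihydroxy-6-methoxy-5-methylphenyl)-2-methylpropan-1-one | CC(C)C(=O)c1c(OC)c(C)c(O)cc1O
F11 | step 9 | 1-[3-[(dimethylamino)methyl]-2,4-dihydroxy-6-methoxy-5-methylphenyl]ethan-1-one | CC(=O)c1c(OC)c(C)c(O)c(CN(C)C)c1O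
F12 | step 9 | 1-[3-[(dimethylamino)methyl]-2,4-dihydroxy-6-methoxy-5-methylphenyl]-2-methylpropan-1-one | CC(C)C(=O)c1c(OC)c(C)c(O)c(CN(C)C)c1O
F13 | step 9 | 4-acetyl-3-hydroxy-5-methoxy-6-methyl-2-methylidenecyclohexa-3,5-dien-1-one | CC(=O)C1=C(O)C(=C)C(=O)C(C)=C1OC
F14 | step 9 | (2R)-1-[3-[(3-acetyl-2,6-dihydroxy-4-methoxy-5-methylphenyl)methyl]-2,4,6-trihydroxyphenyl]-2-methylbutan-1-one | CC[C@@H](C)C(=O)c1c(O)cc(O)c(Cc2c(O)c(C)c(OC)c(C(C)=O)c2O)c1O
F15 | step 9 | 3-hydroxy-5-methoxy-6-methyl-2-methylidene-4-(2-methylpropanoyl)cyclohexa-3,5-dien-1-one | CC(C)C(=O)C1=C(O)C(=C)C(=O)C(C)=C1OC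
F16 | step 5 | (2R)-N-methoxy-N,2-dimethylbutanamide | CC[C@@H](C)C(=O)N(C)OC
F17 | step 5 | 1,3,5-tris(methoxymethoxy)benzene | COCOc1cc(OCOC)cc(OCOC)c1
F18 | step 5 | 2-lithio-1,3,5-tris(methoxymethoxy)benzene | [Li]c1c(OCOC)cc(OCOC)cc1OCOC
F19 | step 5 | (2R)-2-methyl-1-[2,4,6-tris(methoxymethoxy)phenyl]butan-1-one | CC[C@@H](C)C(=O)c1c(OCOC)cc(OCOC)cc1OCOC
F20 | step 7 | (2R)-1-[3-[(3-acetyl-2,6-dihydroxy-5-methylphenyl)methyl]-5-[(dimethylamino)methyl]-2,4,6-trihydroxyphenyl]-2-methylbutan-1-one | CC[C@@H](C)C(=O)c1c(O)c(CN(C)C)c(O)c(Cc2c(O)c(C)cc(C(C)=O)c2O)c1O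
F21 | step 7 | 2-[(3-acetyl-2,6-dihydroxy-5-methylphenyl)methyl]-3,5-dihydroxy-4-[(2R)-2-methylbutanoyl]-6-methylidenecyclohexa-2,4-dien-1-one | CC[C@@H](C)C(=O)C1=C(O)C(=C)C(=O)C(Cc2c(O)c(C)cc(C(C)=O)c2O)=C1O
F0 | step 10 | none | none
A1 | alternative 1 | benzannulation product: deacyl trimer with ring A C2 hydroxyl free, C4 and C6 as triisopropylsilyl ethers, C1 unsubstituted, outer phenols as benzyl ethers | Oc1cc(O[Si](C(C)C)(C(C)C)C(C)C)c(Cc2c(OCc3ccccc3)c(C)c(OC)c(C(=O)C(C)C)c2OCc2ccccc2)c(O[Si](C(C)C)(C(C)C)C(C)C)c1Cc1c(OCc2ccccc2)c(C)c(OC)c(C(C)=O)c1OCc1ccccc1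
A2 | alternative 1 | 4-[[3-acetyl-2,6-bis(benzyloxy)-4-methoxy-5-methylphenyl]methyl]-2-[[2,6-bis(benzyloxy)-4-methoxy-3-methyl-5-(2-methylpropanoyl)phenyl]methyl]-3-(triisopropylsiloxy)cyclobut-2-en-1-one (racemic at C4) | O=C1C(Cc2c(OCc3ccccc3)c(C)c(OC)c(C(C)=O)c2OCc2ccccc2)C(O[Si](C(C)C)(C(C)C)C(C)C)=C1Cc1c(OCc2ccccc2)c(C)c(OC)c(C(=O)C(C)C)c1OCc1ccccc1
A3 | alternative 1 | (triisopropylsiloxy)ethyne | C#CO[Si](C(C)C)(C(C)C)C(C)C
A4 | alternative 2 | Claisen product: deacyl trimer with complete rings B and C and ring A as its tris(benzyl ether) | CC(=O)c1c(O)c(Cc2c(OCc3ccccc3)cc(OCc3ccccc3)c(Cc3c(O)c(C)c(OC)c(C(=O)C(C)C)c3O)c2OCc2ccccc2)c(O)c(C)c1OC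
A5 | alternative 2 | 1,3,5-tris(benzyloxy)benzene carrying, through methylene groups on C2 of each chain, a methyl 5-methoxy-4-methyl-3,7-dioxooct-5-enoate chain and a methyl 5-methoxy-4,8-dimethyl-3,7-dioxonon-5-enoate chain (mixture of stereoisomers) | COC(=O)C(Cc1c(OCc2ccccc2)cc(OCc2ccccc2)c(CC(C(=O)OC)C(=O)C(C)C(OC)=CC(=O)C(C)C)c1OCc1ccccc1)C(=O)C(C)C(OC)=CC(C)=O
A6 | alternative 3 | aryne insertion product: target with ring A C2 hydroxyl free and the other six hydroxyls as benzyl ethers | CC[C@@H](C)C(=O)c1c(O)c(Cc2c(OCc3ccccc3)c(C)c(OC)c(C(C)=O)c2OCc2ccccc2)c(OCc2ccccc2)c(Cc2c(OCc3ccccc3)c(C)c(OC)c(C(=O)C(C)C)c2OCc2ccccc2)c1OCc1ccccc1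
A7 | alternative 3 | ring A aryne precursor: C1 trimethylsilyl, C2 trifluoromethanesulfonate, C4 and C6 benzyl ethers, both benzyl-protected arms at C3 and C5 | C[Si](C)(C)c1c(OS(=O)(=O)C(F)(F)F)c(Cc2c(OCc3ccccc3)c(C)c(OC)c(C(C)=O)c2OCc2ccccc2)c(OCc2ccccc2)c(Cc2c(OCc3ccccc3)c(C)c(OC)c(C(=O)C(C)C)c2OCc2ccccc2)c1OCc1ccccc1
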